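**Retrosynthetic overview**

1. Drimane numbering is used: ring A = C1–C2–C3–C4–C5–C10, ring B = C5–C6–C7–C8–C9–C10, C11 = the OCH2 carbon on C9, C12 = the exocyclic CH2 on C8.
2. Enabling feature: ring B is a 3-methylidenecyclohexene (C6=C7 inside the ring, C8=C12 outside it). This is the retron of a Diels–Alder reaction between a vinylallene (C5=C6–C7=C8=C12) and the C9=C10 alkene. The saturated atoms C1–C4 of ring A link C10 to C5 as a four-carbon tether that carries the C4 gem-dimethyl group and the C3 carbinol.
3. Key disconnection: C5–C10 and C8–C9 are cut together. This opens rings A and B to an acyclic (2E,8E)-tetraenal whose only stereocentre is C3. C11 is raised to the aldehyde level for activation and reduced again in the same flask.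
4. Order of rings: the two coumarin rings are bought with umbelliferone. Rings B and A are closed in one cycloaddition, ring A by the C5–C10 bond, and no ring is closed afterwards. The C11–O aryl ether (Mitsunobu reaction) and release of the C3 hydroxyl follow.
5. The tetraenal is built linearly from geranyl acetate (C1–C3, C9–C11, C10 methyl), 3-methylbuta-1,2-diene (C4, its two methyls, C5; the asymmetric reverse prenylation sets C3), vinyl-Bpin (C6) and methyl propargyl carbonate (C7, C8, C12).

Key step: step 8

Assumption: (−)-diisopinocampheylborane and methyl prop-2-yn-1-yl carbonate are taken as purchasable. Otherwise each is one routine operation, from (+)-α-pinene/BH3·SMe2 and from propargyl alcohol/methyl chloroformate respectively.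

**Route**

Step 1
Reactants: 1 geranyl acetate
Product: 3 (2E)-3-methyl-6-oxohex-2-en-1-yl acetate, via ozonide 2 (not isolated)
Conditions: O3 (1 equiv, Sudan Red 7B end point), CH2Cl2, −78 °C; then Me2S, −78 °C → rt
Reagents that add atoms: ozone, [O-][O+]=O
Why: In this Criegee ozonolysis the electron-rich isopropylidene alkene should react much faster than the alkene deactivated by the allylic acetoxy group, so the E-trisubstituted alkene (later C9=C10) is kept with its geometry.

Step 2
Reactants: 3 (2E)-3-methyl-6-oxohex-2-en-1-yl acetate; 4 3-methylbuta-1,2-diene; 5 (−)-diisopinocampheylborane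
Product: 8 (2E,6R)-6-hydroxy-3,7,7-trimethylnona-2,8-dien-1-yl acetate, via prenylborane 6 (not isolated), via borinate 7 (not isolated)
Conditions: 4 + 5, THF, −25 °C; then 3, Et2O, −78 °C; then NaBO3·4H2O, THF/H2O, rt
Reagents that add atoms: none
Why: Hydroboration of the allene at its CH2 terminus gives the prenylborane, which adds to the aldehyde through its γ-carbon in a closed Zimmerman–Traxler chair (Brown asymmetric allylboration, reverse-prenyl mode), forming C3–C4 with the gem-dimethyl group and a vinyl handle, while the isopinocampheyl groups derived from (+)-α-pinene select the aldehyde face that gives the 6R carbinol (drimane C3, R) and perborate frees the alcohol without touching the acetate.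

Step 3
Reactants: 8 (2E,6R)-6-hydroxy-3,7,7-trimethylnona-2,8-dien-1-yl acetate
Product: 9 (2E,6R)-3,7,7-trimethyl-6-(triethylsilyloxy)nona-2,8-dien-1-yl acetate
Conditions: TESOTf, 2,6-lutidine, CH2Cl2, −78 → 0 °C
Reagents that add atoms: triethylsilyl trifluoromethanesulfonate (TESOTf), CC[Si](CC)(CC)OS(=O)(=O)C(F)(F)F
Why: Silylation with the reactive silyl triflate overcomes the hindrance next to the quaternary carbon, and the ether later blocks oxa-Michael addition of this oxygen to the enal and serves as the equatorial control group of the key step.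

Step 4
Reactants: 9 (2E,6R)-3,7,7-trimethyl-6-(triethylsilyloxy)nona-2,8-dien-1-yl acetate
Product: 10 (2E,6R)-3,7,7-trimethyl-6-(triethylsilyloxy)nona-2,8-dien-1-ol
Conditions: K2CO3 (cat.), MeOH, 0 °C → rt
Reagents that add atoms: none
Why: Base-catalysed transesterification removes the primary allylic acetate, which would ionise under the later palladium catalysis, and leaves the hindered silyl ether intact.

Step 5
Reactants: 10 (2E,6R)-3,7,7-trimethyl-6-(triethylsilyloxy)nona-2,8-dien-1-ol; 11 vinylboronic acid pinacol ester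
Product: 12 (2E,6R,8E)-3,7,7-trimethyl-9-(4,4,5,5-tetramethyl-1,3,2-dioxaborolan-2-yl)-6-(triethylsilyloxy)nona-2,8-dien-1-ol
Conditions: second-generation Hoveyda–Grubbs catalyst (5–10 mol %), 11 (3 equiv), CH2Cl2, 40 °C
Reagents that add atoms: none
Why: In this olefin cross-metathesis only the monosubstituted vinyl group can engage the ruthenium alkylidene (the trisubstituted alkene is inert), loss of ethene drives the exchange, and the bulk of the quaternary carbon and of the boronate should enforce the E geometry of C5=C6.

Step 6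
Reactants: 12 (2E,6R,8E)-3,7,7-trimethyl-9-(4,4,5,5-tetramethyl-1,3,2-dioxaborolan-2-yl)-6-(triethylsilyloxy)nona-2,8-dien-1-ol; 13 methyl prop-2-yn-1-yl carbonate
Product: 14 (2E,6R,8E)-3,7,7-trimethyl-6-(triethylsilyloxy)dodeca-2,8,10,11-tetraen-1-ol
Conditions: Pd(PPh3)4 (5 mol %), 13 (1.5 equiv), THF, 50 °C
Reagents that add atoms: none
Why: In this Suzuki–Miyaura-type coupling of a propargylic carbonate, zerovalent palladium ionises 13 in the SN2′ sense with loss of CO2 to an allenylpalladium methoxide, the methoxide triggers base-free transmetalation from boron, and reductive elimination forms C6–C7 with retention of the E alkene to give the vinylallene.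

Step 7
Reactants: 14 (2E,6R,8E)-3,7,7-trimethyl-6-(triethylsilyloxy)dodeca-2,8,10,11-tetraen-1-ol
Product: 15 (2E,6R,8E)-3,7,7-trimethyl-6-(triethylsilyloxy)dodeca-2,8,10,11-tetraenal
Conditions: MnO2 (activated, excess), CH2Cl2, rt
Reagents that add atoms: none
Why: Neutral MnO2 oxidation of the allylic alcohol gives the enal without E/Z scrambling and without touching the vinylallene, so the activated dienophile is unmasked only just before the cycloaddition.

Step 8
Reactants: 15 (2E,6R,8E)-3,7,7-trimethyl-6-(triethylsilyloxy)dodeca-2,8,10,11-tetraenal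
Product: 17 [(1R,4aS,6R,8aR)-5,5,8a-trimethyl-2-methylidene-6-(triethylsilyloxy)-1,2,4a,5,6,7,8,8a-octahydronaphthalen-1-yl]methanol, via cycloadduct aldehyde 16 (not isolated)
Conditions: Me2AlCl (1.2 equiv), CH2Cl2 (0.01 M), −78 → −20 °C; then i-Bu2AlH (1.5 equiv), −78 °C; aq. potassium sodium tartrate
Reagents that add atoms: none
Why: Me2AlCl binds the formyl oxygen of 15 and lowers the LUMO of the C9=C10 alkene, which adds suprafacially to the s-cis diene C5=C6–C7=C8 of the vinylallene in a concerted, asynchronous [4+2] cycloaddition, while the orthogonal C8=C12 π bond takes no part and emerges as the exocyclic methylene next to the new C6=C7 bond; i-Bu2AlH then reduces the deconjugated, epimerisable aldehyde 16 in the same flask before C9 can enolise. The closest known reaction types are the Lewis-acid-promoted intramolecular Diels–Alder reaction of (2E,8E,10E)-undeca-2,8,10-trienals to trans-fused octalins and the intramolecular Diels–Alder reaction of vinylallenes. Ring B is closed as the six-membered cycloaddition ring by both new σ bonds (C5–C10 and C8–C9), and ring A is closed in the fused (type 1) mode by the C5–C10 bond across the four-carbon tether C1–C4, which sits in a chair. C9 and C10 are set relative to each other by the E geometry of the enal (C11 cis to the C10 methyl), C5 relative to C10 by the E geometry of C5=C6 together with the endo position of the complexed formyl group, which puts the tether anti and makes the ring fusion trans, and all three relative to C3 by the chair in which the OSiEt3 group is equatorial, so that 3R is relayed to 5S, 9R and 10R. The step needs endo over exo, one diene face over the other and fused over bridged addition: the first rests on Lewis-acid complexation of the formyl group (the syn-axial contact between one C4 methyl and a C10 substituent is paid in both fusion modes and gives no bias), the second on the cost of an axial silyloxy group facing C1–H and C5–H, and the third on the short tether. The low reactivity of a β,β-disubstituted dienophile is offset by the sp carbon C8, which has no inside substituent in the s-cis form, by the release of allene strain and by the Thorpe–Ingold effect of the C4 gem-dimethyl group.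

Step 9
Reactants: 17 [(1R,4aS,6R,8aR)-5,5,8a-trimethyl-2-methylidene-6-(triethylsilyloxy)-1,2,4a,5,6,7,8,8a-octahydronaphthalen-1-yl]methanol; 18 umbelliferone (7-hydroxy-2H-chromen-2-one)
Product: 19 7-{[(1R,4aS,6R,8aR)-5,5,8a-trimethyl-2-methylidene-6-(triethylsilyloxy)-1,2,4a,5,6,7,8,8a-octahydronaphthalen-1-yl]methoxy}-2H-chromen-2-one
Conditions: PPh3, DIAD, THF, 0 °C → rt
Reagents that add atoms: none
Why: In this Mitsunobu etherification the acidic phenol displaces the alkoxyphosphonium ion at the primary carbon C11, so no stereocentre is touched and the weakly basic phenoxide should not cause elimination towards C9.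

Step 10
Reactants: 19 7-{[(1R,4aS,6R,8aR)-5,5,8a-trimethyl-2-methylidene-6-(triethylsilyloxy)-1,2,4a,5,6,7,8,8a-octahydronaphthalen-1-yl]methoxy}-2H-chromen-2-one
Product: 20 7-{[(1R,4aS,6R,8aR)-6-hydroxy-5,5,8a-trimethyl-2-methylidene-1,2,4a,5,6,7,8,8a-octahydronaphthalen-1-yl]methoxy}-2H-chromen-2-one (target)
Conditions: HF·pyridine, pyridine, THF, 0 °C → rt
Reagents that add atoms: none
Why: Buffered fluoride-mediated desilylation cleaves the Si–O bond only, so the C3 configuration, the acid-sensitive diene, the aryl ether and the coumarin lactone should all survive.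

**Compound list**

1 | geranyl acetate, (2E)-3,7-dimethylocta-2,6-dien-1-yl acetate | CC(C)=CCC/C(C)=C/COC(C)=O | starting material
2 | ozonide, (2E)-5-(5,5-dimethyl-1,2,4-trioxolan-3-yl)-3-methylpent-2-en-1-yl acetate | CC1(C)OOC(CC/C(C)=C/COC(C)=O)O1 | intermediate
3 | (2E)-3-methyl-6-oxohex-2-en-1-yl acetate | O=CCC/C(C)=C/COC(C)=O | intermediate
4 | 3-methylbuta-1,2-diene | CC(C)=C=C | starting material
5 | (−)-diisopinocampheylborane, from (+)-α-pinene | B([C@@H]1C[C@@H]2C[C@H]([C@H]1C)C2(C)C)[C@@H]1C[C@@H]2C[C@H]([C@H]1C)C2(C)C | starting material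
6 | prenylborane, B-(3-methylbut-2-en-1-yl)diisopinocampheylborane | CC(C)=CCB([C@@H]1C[C@@H]2C[C@H]([C@H]1C)C2(C)C)[C@@H]1C[C@@H]2C[C@H]([C@H]1C)C2(C)C | intermediate
7 | borinate, diisopinocampheylborinic ester of 8 | C=CC(C)(C)[C@H](OB([C@@H]1C[C@@H]2C[C@H]([C@H]1C)C2(C)C)[C@@H]1C[C@@H]2C[C@H]([C@H]1C)C2(C)C)CC/C(C)=C/COC(C)=O | intermediate
8 | (2E,6R)-6-hydroxy-3,7,7-trimethylnona-2,8-dien-1-yl acetate | C=CC(C)(C)[C@H](O)CC/C(C)=C/COC(C)=O | intermediate
9 | (2E,6R)-3,7,7-trimethyl-6-(triethylsilyloxy)nona-2,8-dien-1-yl acetate | C=CC(C)(C)[C@H](O[Si](CC)(CC)CC)CC/C(C)=C/COC(C)=O | intermediate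
10 | (2E,6R)-3,7,7-trimethyl-6-(triethylsilyloxy)nona-2,8-dien-1-ol | C=CC(C)(C)[C@H](O[Si](CC)(CC)CC)CC/C(C)=C/CO | intermediate
11 | vinylboronic acid pinacol ester | C=CB1OC(C)(C)C(C)(C)O1 | starting material
12 | (2E,6R,8E)-3,7,7-trimethyl-9-(4,4,5,5-tetramethyl-1,3,2-dioxaborolan-2-yl)-6-(triethylsilyloxy)nona-2,8-dien-1-ol | CC1(C)OB(/C=C/C(C)(C)[C@H](O[Si](CC)(CC)CC)CC/C(C)=C/CO)OC1(C)C | intermediate
13 | methyl prop-2-yn-1-yl carbonate | C#CCOC(=O)OC | starting material
14 | (2E,6R,8E)-3,7,7-trimethyl-6-(triethylsilyloxy)dodeca-2,8,10,11-tetraen-1-ol | C=C=C/C=C/C(C)(C)[C@H](O[Si](CC)(CC)CC)CC/C(C)=C/CO | intermediate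
15 | (2E,6R,8E)-3,7,7-trimethyl-6-(triethylsilyloxy)dodeca-2,8,10,11-tetraenal | C=C=C/C=C/C(C)(C)[C@H](O[Si](CC)(CC)CC)CC/C(C)=C/C=O | intermediate
16 | (1R,4aS,6R,8aR)-5,5,8a-trimethyl-2-methylidene-6-(triethylsilyloxy)-1,2,4a,5,6,7,8,8a-octahydronaphthalene-1-carbaldehyde | C=C1C=C[C@@H]2C(C)(C)[C@H](O[Si](CC)(CC)CC)CC[C@@]2(C)[C@@H]1C=O | intermediate
17 | [(1R,4aS,6R,8aR)-5,5,8a-trimethyl-2-methylidene-6-(triethylsilyloxy)-1,2,4a,5,6,7,8,8a-octahydronaphthalen-1-yl]methanol | C=C1C=C[C@@H]2C(C)(C)[C@H](O[Si](CC)(CC)CC)CC[C@@]2(C)[C@@H]1CO | intermediate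
18 | umbelliferone, 7-hydroxy-2H-chromen-2-one | Oc1ccc2ccc(=O)oc2c1 | starting material
19 | 7-{[(1R,4aS,6R,8aR)-5,5,8a-trimethyl-2-methylidene-6-(triethylsilyloxy)-1,2,4a,5,6,7,8,8a-octahydronaphthalen-1-yl]methoxy}-2H-chromen-2-one | C=C1C=C[C@@H]2C(C)(C)[C@H](O[Si](CC)(CC)CC)CC[C@@]2(C)[C@@H]1COc1ccc2ccc(=O)oc2c1 | intermediate
20 | 7-{[(1R,4aS,6R,8aR)-6-hydroxy-5,5,8a-trimethyl-2-methylidene-1,2,4a,5,6,7,8,8a-octahydronaphthalen-1-yl]methoxy}-2H-chromen-2-one | C=C1C=C[C@@H]2C(C)(C)[C@H](O)CC[C@@]2(C)[C@@H]1COc1ccc2ccc(=O)oc2c1 | target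

**Step count**

- Total step count: 10
- Longest linear sequence: 10 steps (1 → 20)

**Three steps most likely to fail**

**1. Step 8.** Two things may go wrong:
- Diastereocontrol may be lost by leakage through the exo transition state or through the chair with an axial silyloxy group.
- The Lewis acid may oligomerise the vinylallene before the hindered C5–C10 bond forms.

The fallback uses auxiliary control at the carboxylic acid level. It sets out from 15 and returns at 17. Pinnick oxidation of 15 (NaClO2, NaH2PO4, 2-methylbut-2-ene, t-BuOH/H2O) should give the tetraenoic acid F1. Pivaloyl chloride and Et3N turn it into the mixed pivalic anhydride F2, which acylates lithiated (R)-4-benzyl-1,3-oxazolidin-2-one to the N-enoyl imide F3. With Me2AlCl (more than 1 equiv, CH2Cl2, −30 °C) both imide carbonyls chelate aluminium and the benzyl group shields one face of the s-cis enoyl unit. This bias acts in the same direction as the C3 substituent, so the cycloadduct imide F4 is expected with the same 5S,9R,10R configuration. LiBH4 (Et2O, 1 equiv H2O, 0 °C) removes the auxiliary reductively and gives 17.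

**2. Step 5.** The metathesis may be slow or stall, because the vinyl group is flanked by the quaternary C4 and the silyloxy-bearing C3. Catalyst decay and self-metathesis of 11 would then take over.

The fallback replaces metathesis with alkyne hydroboration. It sets out from 3 and returns at 12. NaBH4 (MeOH, 0 °C) reduces 3 to the primary alcohol F5. Ruthenium-catalysed transfer-hydrogenative C–C coupling of this alcohol with 2-methyl-4-(trimethylsilyl)but-1-en-3-yne gives the gem-dimethyl homopropargylic silylalkyne carbinol F6 (Ru(O2CCF3)2(CO)(PPh3)2, the BINAP enantiomer that delivers the 6R product, THF, 95 °C). TESOTf/2,6-lutidine gives the triethylsilyl ether F7. K2CO3/MeOH removes the acetyl group and the alkynyl trimethylsilyl group in one operation to give the terminal alkyne F8. Copper-catalysed borylation–protonation (CuCl, NaOt-Bu, Xantphos, B2pin2, MeOH, THF, rt) tolerates the free hydroxyl group and places boron at the unhindered terminus by syn addition, which gives 12.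

**3. Step 6.** Three things may go wrong:
- Coupling may occur through the propargyl terminus instead of the allenyl terminus.
- The pinacol ester may protodeboronate under base-free conditions.
- Carbonate exchange at the free C11 hydroxyl may be followed by allylic ionisation.

The fallback reverses the polarity and uses a Stille coupling. It sets out from 12 and returns at 14. NaOH, then I2 (THF, 0 °C), converts 12 with retention into the (E)-alkenyl iodide F9. This is coupled with commercial allenyltributylstannane (Pd2(dba)3, AsPh3, NMP, rt). The allenyl group should be transferred from tin without transposition to give 14.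

**Further compounds**

F1 | step 8 | (2E,6R,8E)-3,7,7-trimethyl-6-(triethylsilyloxy)dodeca-2,8,10,11-tetraenoic acid | C=C=C/C=C/C(C)(C)[C@H](O[Si](CC)(CC)CC)CC/C(C)=C/C(=O)O
F2 | step 8 | mixed anhydride of F1 with pivalic acid | C=C=C/C=C/C(C)(C)[C@H](O[Si](CC)(CC)CC)CC/C(C)=C/C(=O)OC(=O)C(C)(C)C
F3 | step 8 | (4R)-4-benzyl-3-[(2E,6R,8E)-3,7,7-trimethyl-6-(triethylsilyloxy)dodeca-2,8,10,11-tetraenoyl]-1,3-oxazolidin-2-one | C=C=C/C=C/C(C)(C)[C@H](O[Si](CC)(CC)CC)CC/C(C)=C/C(=O)N1[C@H](Cc2ccccc2)COC1=O
F4 | step 8 | (4R)-4-benzyl-3-{[(1R,4aS,6R,8aR)-5,5,8a-trimethyl-2-methylidene-6-(triethylsilyloxy)-1,2,4a,5,6,7,8,8a-octahydronaphthalen-1-yl]carbonyl}-1,3-oxazolidin-2-one | C=C1C=C[C@@H]2C(C)(C)[C@H](O[Si](CC)(CC)CC)CC[C@@]2(C)[C@@H]1C(=O)N1[C@H](Cc2ccccc2)COC1=O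
F5 | step 5 | (2E)-6-hydroxy-3-methylhex-2-en-1-yl acetate | OCCC/C(C)=C/COC(C)=O
F6 | step 5 | (2E,6R)-6-hydroxy-3,7,7-trimethyl-9-(trimethylsilyl)non-2-en-8-yn-1-yl acetate | C[Si](C)(C)C#CC(C)(C)[C@H](O)CC/C(C)=C/COC(C)=O
F7 | step 5 | (2E,6R)-3,7,7-trimethyl-6-(triethylsilyloxy)-9-(trimethylsilyl)non-2-en-8-yn-1-yl acetate | C[Si](C)(C)C#CC(C)(C)[C@H](O[Si](CC)(CC)CC)CC/C(C)=C/COC(C)=O
F8 | step 5 | (2E,6R)-3,7,7-trimethyl-6-(triethylsilyloxy)non-2-en-8-yn-1-ol | C#CC(C)(C)[C@H](O[Si](CC)(CC)CC)CC/C(C)=C/CO
F9 | step 6 | (2E,6R,8E)-9-iodo-3,7,7-trimethyl-6-(triethylsilyloxy)nona-2,8-dien-1-ol | I/C=C/C(C)(C)[C@H](O[Si](CC)(CC)CC)CC/C(C)=C/CO
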